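The target is the mono-seco acid of a twofold-symmetric 6,6′-linked bis(chromanone lactone). Everything rests on opening each pyranone ring at its aryl ether bond O1–C2, which lies β to the C4 ketone (an oxa-Michael retron). The key step closes both rings at once: a cinchona squaramide-catalysed 6-endo-trig oxa-Michael addition in which the acidic butenolide C5′–H lets E/Z isomers and C5′ epimers equilibrate, so the mixture is funnelled into the (2S,5′R) array. Its precursor is an open-chain biaryl bis(2′-hydroxyaryl enone) carrying butenolides, assembled from a symmetric dialdehyde. Hydrogenation then sets the methyl centres and frees the phenols, and opening one lactone gives the target.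

Key step: step 11

Remark: the squaramide in step 11 has to deliver the phenoxide to the face of C2 that gives the (S) configuration (the pseudoenantiomer that does so is assigned by a test reaction), and the γ-hydroxy acid 18 is assumed to survive isolation at pH 4 and 0 °C without relactonising.

Step 1
Reactants: 1 2,6-dihydroxybenzaldehyde
Product: 2 2-(benzyloxy)-6-hydroxybenzaldehyde
Conditions: BnBr (1.0 equiv), K2CO3 (1.0 equiv), acetone, reflux
Reagents that add atoms: benzyl bromide, BrCc1ccccc1
Why: Williamson mono-O-alkylation, which should stop at the monoether because the remaining phenol is held in a hydrogen bond to the aldehyde and is a much poorer nucleophile.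

Step 2
Reactants: 2 2-(benzyloxy)-6-hydroxybenzaldehyde
Product: 3 2-(benzyloxy)-3-bromo-6-hydroxybenzaldehyde
Conditions: NBS (1.0 equiv), MeCN, 0 °C
Reagents that add atoms: N-bromosuccinimide, O=C1CCC(=O)N1Br
Why: electrophilic aromatic bromination in which the free hydroxyl, the strongest donor, directs to its para position, which is the carbon next to the benzyloxy group.

Step 3
Reactants: 3 2-(benzyloxy)-3-bromo-6-hydroxybenzaldehyde
Product: 4 2-(benzyloxy)-3-bromo-6-(methoxymethoxy)benzaldehyde
Conditions: MOMCl, iPr2NEt, CH2Cl2, 0 °C to rt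
Reagents that add atoms: chloromethyl methyl ether, COCCl
Why: O-alkylation of the phenol to an acetal that blocks it through the organometallic steps and can later be removed by acid without touching the benzyl ether.

Step 4
Reactants: 4 2-(benzyloxy)-3-bromo-6-(methoxymethoxy)benzaldehyde
Product: 5 2-(benzyloxy)-6-(methoxymethoxy)-3-(4,4,5,5-tetramethyl-1,3,2-dioxaborolan-2-yl)benzaldehyde
Conditions: bis(pinacolato)diboron (1.2 equiv), PdCl2(dppf) (5 mol %), KOAc (3.0 equiv), 1,4-dioxane, 90 °C; carried out on one half of the stock of 4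
Reagents that add atoms: bis(pinacolato)diboron, CC1(C)OB(OC1(C)C)B1OC(C)(C)C(C)(C)O1
Why: Miyaura borylation (oxidative addition of zerovalent palladium into the aryl bromide, acetate-assisted transmetallation with the diboron, reductive elimination), which tolerates the aldehyde and both ethers and, with the weak acetate base, should not run on to a biaryl.

Step 5
Reactants: 4 2-(benzyloxy)-3-bromo-6-(methoxymethoxy)benzaldehyde; 5 2-(benzyloxy)-6-(methoxymethoxy)-3-(4,4,5,5-tetramethyl-1,3,2-dioxaborolan-2-yl)benzaldehyde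
Product: 6 2,2′-bis(benzyloxy)-4,4′-bis(methoxymethoxy)-[1,1′-biphenyl]-3,3′-dicarbaldehyde
Conditions: 4 (1.0 equiv), 5 (1.1 equiv), Pd(OAc)2 (5 mol %), SPhos (10 mol %), K3PO4 (3.0 equiv), toluene–H2O (10:1), 80 °C
Reagents that add atoms: none
Why: Suzuki–Miyaura cross-coupling of the aryl bromide with the boronate made from the same bromide, which joins one molecule of each partner into the symmetric biaryl, with the electron-rich biarylphosphine carrying the coupling in which each partner has one ortho substituent and the phosphate base sparing the non-enolisable aldehydes.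

Step 6
Reactants: 6 2,2′-bis(benzyloxy)-4,4′-bis(methoxymethoxy)-[1,1′-biphenyl]-3,3′-dicarbaldehyde; 7 methyl propiolate
Product: 9 dimethyl 4,4′-[2,2′-bis(benzyloxy)-4,4′-bis(methoxymethoxy)-[1,1′-biphenyl]-3,3′-diyl]bis(4-hydroxybut-2-ynoate), via lithium methyl propiolate 8 (not isolated)
Conditions: 7 (2.6 equiv), LiN(SiMe3)2 (2.5 equiv), THF, −78 °C; then 6, −78 °C; aq. NH4Cl
Reagents that add atoms: none
Why: 1,2-addition of a lithium acetylide to both aldehydes, forming carbinol centres without control that are erased in step 7.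

Step 7
Reactants: 9 dimethyl 4,4′-[2,2′-bis(benzyloxy)-4,4′-bis(methoxymethoxy)-[1,1′-biphenyl]-3,3′-diyl]bis(4-hydroxybut-2-ynoate)
Product: 10 dimethyl (2E,2′E)-4,4′-[2,2′-bis(benzyloxy)-4,4′-bis(methoxymethoxy)-[1,1′-biphenyl]-3,3′-diyl]bis(4-oxobut-2-enoate)
Conditions: DABCO (20 mol %), DMSO, rt
Reagents that add atoms: none
Why: amine-catalysed redox isomerisation of a γ-hydroxy-α,β-alkynoate to the (E)-γ-oxo-α,β-enoate, by deprotonation of the carbinol C–H that is activated through the alkynoate and tautomerisation of the resulting allenol.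

Step 8
Reactants: 11 4-methylfuran-2(5H)-one
Product: 12 tert-butyldimethyl[(4-methylfuran-2-yl)oxy]silane
Conditions: TBSOTf (1.1 equiv), Et3N (1.3 equiv), CH2Cl2, 0 °C
Reagents that add atoms: tert-butyldimethylsilyl trifluoromethanesulfonate, CC(C)(C)[Si](C)(C)OS(=O)(=O)C(F)(F)F
Why: soft enolisation and O-silylation of the butenolide, driven by formation of the aromatic 2-silyloxyfuran.

Step 9
Reactants: 10 dimethyl (2E,2′E)-4,4′-[2,2′-bis(benzyloxy)-4,4′-bis(methoxymethoxy)-[1,1′-biphenyl]-3,3′-diyl]bis(4-oxobut-2-enoate); 12 tert-butyldimethyl[(4-methylfuran-2-yl)oxy]silane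
Product: 14 MOM-protected bis(enone butenolide) as a mixture of E/Z isomers plus C5′ epimers (full name in the compound list), via bis(silyl enol ether) 13 (not isolated)
Conditions: 12 (2.5 equiv), TBSOTf (20 mol %), CH2Cl2, −78 °C; pyridine quench, solvent switch; then Pd(OAc)2 (20 mol %), O2 (1 atm), DMSO, 40 °C
Reagents that add atoms: none
Why: vinylogous Mukaiyama–Michael addition of the furan C5 to the alkene carbon β to the silyl-activated ketone (the ester-bearing carbon), followed by Saegusa–Ito dehydrogenation of the silyl enol ether so formed (palladium enolate, β-hydride elimination of the C2–H), which restores the C2=C3 double bond and erases the stereocentres of the addition.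

Step 10
Reactants: 14 MOM-protected bis(enone butenolide)
Product: 15 dimethyl 4,4′-[2,2′-bis(benzyloxy)-4,4′-dihydroxy-[1,1′-biphenyl]-3,3′-diyl]bis[2-(3-methyl-5-oxo-2,5-dihydrofuran-2-yl)-4-oxobut-2-enoate], mixture of isomers
Conditions: TFA–CH2Cl2 (1:10), 0 °C; pH 7 buffer work-up
Reagents that add atoms: none
Why: acidolysis of the two aryl MOM acetals, which are especially labile ortho to a carbonyl, under conditions that leave benzyl ethers, esters and butenolides alone and avoid any base that would start an uncatalysed cyclisation.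

Step 11
Reactants: 15 bis(2′-hydroxyaryl enone butenolide), mixture of isomers
Product: 16 dimethyl (2S,2′S)-5,5′-bis(benzyloxy)-2,2′-bis[(2R)-3-methyl-5-oxo-2,5-dihydrofuran-2-yl]-4,4′-dioxo-[6,6′-bichromane]-2,2′-dicarboxylate
Conditions: squaramide made from 9-amino-9-deoxy-epi-quinidine or 9-amino-9-deoxy-epi-quinine and 3,5-bis(trifluoromethyl)aniline (10 mol %, with the pseudoenantiomer chosen for (2S,2′S)-16), toluene–CH2Cl2, −20 °C; citric acid wash
Reagents that add atoms: none
Why: The quinuclidine nitrogen of the bifunctional catalyst deprotonates the free phenol while the squaramide N–H bonds hold the enone carbonyl, and the phenoxide adds to C2, the carbon β to the C4 ketone, giving a chromanone enolate that is protonated at C3 (intramolecular oxa-Michael addition). The closest known reaction type is the cinchona thiourea- or squaramide-catalysed asymmetric cyclisation of 2′-hydroxyaryl enones to chromanones and flavanones. Each of the two pyranone rings closes in the 6-endo-trig mode. C2 is set by the catalyst, which fixes the enone face that the phenoxide reaches, and C5′ is set by the substrate in a dynamic kinetic resolution: the C5′–H is γ to the enone and γ within the butenolide, so E/Z isomers, C5′ epimers and the ylidene-butenolide tautomer interconvert through one dienolate under the amine, and only the epimer that can place its C5′–O bond anti to the incoming phenoxide with C5′–H eclipsing the alkene (polar Felkin–Anh arrangement, minimal allylic strain) closes fast, which corresponds to the (2S,5′R) relation. The step needs 6-endo rather than 5-exo closure (attack at C3, β to the ester), secured because the aryl ketone is the stronger acceptor and gives the more stable enolate; it needs the right phenol, secured by the benzyl ether on the other ortho oxygen; and it needs kinetic control after closure, secured by the much lower acidity of C5′–H once conjugation to the enone is lost and by the low temperature. Because two independent ends cyclise, a minor wrong-handed closure should end mostly in a separable diastereomer, which should raise the enantiomeric purity of 16.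

Step 12
Reactants: 16 bis(chromanone butenolide) bis(benzyl ether)
Product: 17 dimethyl (2S,2′S)-5,5′-dihydroxy-2,2′-bis[(2R,3S)-3-methyl-5-oxooxolan-2-yl]-4,4′-dioxo-[6,6′-bichromane]-2,2′-dicarboxylate
Conditions: H2 (4 bar), Pd/C (10 wt %), EtOAc–MeOH, rt
Reagents that add atoms: none
Why: heterogeneous hydrogenation in which hydrogen adds to each butenolide C=C from the face opposite the quaternary chromanone substituent on C5′, so the methyl group ends cis to it (the 3S centre), while both benzyl ethers are hydrogenolysed in the same operation and the freed 5-hydroxyl hydrogen-bonds to the aryl ketone and protects it.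

Step 13
Reactants: 17 bis(chromanone lactone)
Product: 18 (3S,4R)-4-hydroxy-4-[(2S)-5-hydroxy-6-{(2S)-5-hydroxy-2-(methoxycarbonyl)-2-[(2R,3S)-3-methyl-5-oxooxolan-2-yl]-4-oxochroman-6-yl}-2-(methoxycarbonyl)-4-oxochroman-2-yl]-3-methylbutanoic acid (target)
Conditions: NaOH (3.0 equiv), THF–H2O, 0 °C; then 0.5 M HCl to pH 4, 0 °C; chromatography, with recovered 17 and acid-relactonised diacid returned to the step
Reagents that add atoms: sodium hydroxide, [Na+].[OH-]
Why: saponification (acyl–oxygen cleavage, no stereocentre touched) of one of two equivalent γ-lactones, where two equivalents of base go to the phenols, whose phenoxides disfavour enolisation and retro-oxa-Michael opening, and the hindered tertiary methyl esters should react far more slowly than the unhindered lactone carbonyl; the opening is expected to be statistical, hence the recycling.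

Compound list
1 | 2,6-dihydroxybenzaldehyde | O=Cc1c(O)cccc1O | starting material
2 | 2-(benzyloxy)-6-hydroxybenzaldehyde | O=Cc1c(O)cccc1OCc1ccccc1 | intermediate
3 | 2-(benzyloxy)-3-bromo-6-hydroxybenzaldehyde | O=Cc1c(OCc2ccccc2)c(Br)ccc1O | intermediate
4 | 2-(benzyloxy)-3-bromo-6-(methoxymethoxy)benzaldehyde | COCOc1ccc(Br)c(OCc2ccccc2)c1C=O | intermediate
5 | 2-(benzyloxy)-6-(methoxymethoxy)-3-(4,4,5,5-tetramethyl-1,3,2-dioxaborolan-2-yl)benzaldehyde | COCOc1ccc(B2OC(C)(C)C(C)(C)O2)c(OCc2ccccc2)c1C=O | intermediate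
6 | 2,2′-bis(benzyloxy)-4,4′-bis(methoxymethoxy)-[1,1′-biphenyl]-3,3′-dicarbaldehyde | COCOc1ccc(c(OCc2ccccc2)c1C=O)-c1ccc(OCOC)c(C=O)c1OCc1ccccc1 | intermediate
7 | methyl propiolate (methyl prop-2-ynoate) | C#CC(=O)OC | starting material
8 | lithium methyl propiolate (methyl 3-lithioprop-2-ynoate) | [Li]C#CC(=O)OC | intermediate (not isolated)
9 | dimethyl 4,4′-[2,2′-bis(benzyloxy)-4,4′-bis(methoxymethoxy)-[1,1′-biphenyl]-3,3′-diyl]bis(4-hydroxybut-2-ynoate), mixture of diastereomers | COCOc1ccc(c(OCc2ccccc2)c1C(O)C#CC(=O)OC)-c1ccc(OCOC)c(C(O)C#CC(=O)OC)c1OCc1ccccc1 | intermediate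
10 | dimethyl (2E,2′E)-4,4′-[2,2′-bis(benzyloxy)-4,4′-bis(methoxymethoxy)-[1,1′-biphenyl]-3,3′-diyl]bis(4-oxobut-2-enoate) | COCOc1ccc(c(OCc2ccccc2)c1C(=O)/C=C/C(=O)OC)-c1ccc(OCOC)c(C(=O)/C=C/C(=O)OC)c1OCc1ccccc1 | intermediate
11 | 4-methylfuran-2(5H)-one | CC1=CC(=O)OC1 | starting material
12 | tert-butyldimethyl[(4-methylfuran-2-yl)oxy]silane | Cc1coc(O[Si](C)(C)C(C)(C)C)c1 | intermediate
13 | dimethyl 4,4′-[2,2′-bis(benzyloxy)-4,4′-bis(methoxymethoxy)-[1,1′-biphenyl]-3,3′-diyl]bis{4-[(tert-butyldimethylsilyl)oxy]-2-(3-methyl-5-oxo-2,5-dihydrofuran-2-yl)but-3-enoate}, mixture of stereoisomers | COCOc1ccc(c(OCc2ccccc2)c1C(O[Si](C)(C)C(C)(C)C)=CC(C(=O)OC)C1OC(=O)C=C1C)-c1ccc(OCOC)c(C(O[Si](C)(C)C(C)(C)C)=CC(C(=O)OC)C2OC(=O)C=C2C)c1OCc1ccccc1 | intermediate (not isolated)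
14 | dimethyl 4,4′-[2,2′-bis(benzyloxy)-4,4′-bis(methoxymethoxy)-[1,1′-biphenyl]-3,3′-diyl]bis[2-(3-methyl-5-oxo-2,5-dihydrofuran-2-yl)-4-oxobut-2-enoate], mixture of E/Z isomers and C5′ epimers | COCOc1ccc(c(OCc2ccccc2)c1C(=O)C=C(C(=O)OC)C1OC(=O)C=C1C)-c1ccc(OCOC)c(C(=O)C=C(C(=O)OC)C2OC(=O)C=C2C)c1OCc1ccccc1 | intermediate
15 | dimethyl 4,4′-[2,2′-bis(benzyloxy)-4,4′-dihydroxy-[1,1′-biphenyl]-3,3′-diyl]bis[2-(3-methyl-5-oxo-2,5-dihydrofuran-2-yl)-4-oxobut-2-enoate], mixture of E/Z isomers and C5′ epimers | Oc1ccc(c(OCc2ccccc2)c1C(=O)C=C(C(=O)OC)C1OC(=O)C=C1C)-c1ccc(O)c(C(=O)C=C(C(=O)OC)C2OC(=O)C=C2C)c1OCc1ccccc1 | intermediate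
16 | dimethyl (2S,2′S)-5,5′-bis(benzyloxy)-2,2′-bis[(2R)-3-methyl-5-oxo-2,5-dihydrofuran-2-yl]-4,4′-dioxo-[6,6′-bichromane]-2,2′-dicarboxylate | O=C1C[C@@](C(=O)OC)([C@@H]2OC(=O)C=C2C)Oc2ccc(-c3ccc4c(c3OCc3ccccc3)C(=O)C[C@@](C(=O)OC)([C@@H]3OC(=O)C=C3C)O4)c(OCc3ccccc3)c12 | intermediate
17 | dimethyl (2S,2′S)-5,5′-dihydroxy-2,2′-bis[(2R,3S)-3-methyl-5-oxooxolan-2-yl]-4,4′-dioxo-[6,6′-bichromane]-2,2′-dicarboxylate | O=C1C[C@@](C(=O)OC)([C@@H]2OC(=O)C[C@@H]2C)Oc2ccc(-c3ccc4c(c3O)C(=O)C[C@@](C(=O)OC)([C@@H]3OC(=O)C[C@@H]3C)O4)c(O)c12 | intermediate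
18 | (3S,4R)-4-hydroxy-4-[(2S)-5-hydroxy-6-{(2S)-5-hydroxy-2-(methoxycarbonyl)-2-[(2R,3S)-3-methyl-5-oxooxolan-2-yl]-4-oxochroman-6-yl}-2-(methoxycarbonyl)-4-oxochroman-2-yl]-3-methylbutanoic acid | COC(=O)[C@@]1([C@H](O)[C@@H](C)CC(=O)O)CC(=O)c2c(ccc(-c3ccc4c(c3O)C(=O)C[C@@](C(=O)OC)([C@@H]3OC(=O)C[C@@H]3C)O4)c2O)O1 | target

Total step count: 13. Longest linear sequence: 12 steps (steps 1 to 7 and 9 to 13; step 8 prepares the silyloxyfuran).

Steps most likely to fail

Step 11. The open-chain material may settle into the fully conjugated ylidene-butenolide tautomer and cyclise only sluggishly; the catalyst and the substrate preference at C5′ may not reinforce each other, giving incomplete funnelling; and C5′ may epimerise after ring closure. The fallback closes the pyranone ring before the side chain is attached. It sets out from 10: acidolysis of the MOM groups (TFA, CH2Cl2) and treatment with Et3N let each phenol add to its aroylacrylate, giving dimethyl 5,5′-bis(benzyloxy)-4,4′-dioxo-[6,6′-bichromane]-2,2′-dicarboxylate F1. Dehydrogenation with DDQ in dioxane at 100 °C gives the bis(chromone ester), dimethyl 5,5′-bis(benzyloxy)-4,4′-dioxo-4H,4′H-[6,6′-bichromene]-2,2′-dicarboxylate F2. A direct catalytic asymmetric vinylogous conjugate addition of butenolide 11 to the 2-ester chromones, with the dinuclear zinc catalyst formed from Et2Zn and (S,S)-ProPhenol in THF, then forms the C2–C5′ bonds and both stereocentres at each end. The ligand enantiomer is chosen for the 2S series, and the route is rejoined at 16.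

Step 13. Opening may run past the mono stage, the hydroxy acid may relactonise during acidification, and hydroxide may trigger enolisation with retro-oxa-Michael opening. The fallback moves the differentiation to the protected stage and makes it self-limiting by precipitation. It sets out from 16: hydrogenation over Rh/Al2O3 (H2, 1 atm, EtOAc) reduces the butenolides but keeps the benzyl ethers, giving dimethyl (2S,2′S)-5,5′-bis(benzyloxy)-2,2′-bis[(2R,3S)-3-methyl-5-oxooxolan-2-yl]-4,4′-dioxo-[6,6′-bichromane]-2,2′-dicarboxylate F3. One equivalent of the weakly basic KOSiMe3 in Et2O–THF at 0 °C opens one lactone, and the potassium carboxylate should precipitate and so escape a second opening. Cold acidification to pH 4 gives the mono-seco acid bis(benzyl ether), (3S,4R)-4-[(2S)-5-(benzyloxy)-6-{(2S)-5-(benzyloxy)-2-(methoxycarbonyl)-2-[(2R,3S)-3-methyl-5-oxooxolan-2-yl]-4-oxochroman-6-yl}-2-(methoxycarbonyl)-4-oxochroman-2-yl]-4-hydroxy-3-methylbutanoic acid F4. Neutral hydrogenolysis (H2, Pd/C, EtOAc) then rejoins the route at 18.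

Step 9. The silyloxyfuran may add at the alkene carbon β to the ester instead of β to the ketone, and the dehydrogenation of the hindered silyl enol ether may stall. The fallback brings in the acceptor at the alkyne oxidation level, so no dehydrogenation is needed. It sets out from 9: oxidation with Dess–Martin periodinane (NaHCO3, CH2Cl2, 0 °C) gives the bis(ynone), dimethyl 4,4′-[2,2′-bis(benzyloxy)-4,4′-bis(methoxymethoxy)-[1,1′-biphenyl]-3,3′-diyl]bis(4-oxobut-2-ynoate) F5. DABCO-catalysed conjugate addition of the pronucleophile 11 itself (MeCN, 0 °C) at the alkyne carbon β to the ketone then rejoins the route at 14.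

Further compounds
F1 | step 11 | dimethyl 5,5′-bis(benzyloxy)-4,4′-dioxo-[6,6′-bichromane]-2,2′-dicarboxylate, mixture of stereoisomers | COC(=O)C1CC(=O)c2c(O1)ccc(c2OCc1ccccc1)-c1ccc2OC(CC(=O)c2c1OCc1ccccc1)C(=O)OC
F2 | step 11 | dimethyl 5,5′-bis(benzyloxy)-4,4′-dioxo-4H,4′H-[6,6′-bichromene]-2,2′-dicarboxylate | COC(=O)C1=CC(=O)c2c(O1)ccc(c2OCc1ccccc1)-c1ccc2OC(=CC(=O)c2c1OCc1ccccc1)C(=O)OC
F3 | step 13 | dimethyl (2S,2′S)-5,5′-bis(benzyloxy)-2,2′-bis[(2R,3S)-3-methyl-5-oxooxolan-2-yl]-4,4′-dioxo-[6,6′-bichromane]-2,2′-dicarboxylate | O=C1C[C@@](C(=O)OC)([C@@H]2OC(=O)C[C@@H]2C)Oc2ccc(-c3ccc4c(c3OCc3ccccc3)C(=O)C[C@@](C(=O)OC)([C@@H]3OC(=O)C[C@@H]3C)O4)c(OCc3ccccc3)c12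
F4 | step 13 | (3S,4R)-4-[(2S)-5-(benzyloxy)-6-{(2S)-5-(benzyloxy)-2-(methoxycarbonyl)-2-[(2R,3S)-3-methyl-5-oxooxolan-2-yl]-4-oxochroman-6-yl}-2-(methoxycarbonyl)-4-oxochroman-2-yl]-4-hydroxy-3-methylbutanoic acid | COC(=O)[C@@]1([C@H](O)[C@@H](C)CC(=O)O)CC(=O)c2c(ccc(-c3ccc4c(c3OCc3ccccc3)C(=O)C[C@@](C(=O)OC)([C@@H]3OC(=O)C[C@@H]3C)O4)c2OCc2ccccc2)O1
F5 | step 9 | dimethyl 4,4′-[2,2′-bis(benzyloxy)-4,4′-bis(methoxymethoxy)-[1,1′-biphenyl]-3,3′-diyl]bis(4-oxobut-2-ynoate) | COCOc1ccc(c(OCc2ccccc2)c1C(=O)C#CC(=O)OC)-c1ccc(OCOC)c(C(=O)C#CC(=O)OC)c1OCc1ccccc1
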